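**Retrosynthetic overview**

1. Numbering used throughout: decalin C1–C8a (C1 carries the side chain, C2 the acetonyl group, C3 a methyl, diene C2=C3–C4=C4a, ketone C7, methyls on C6 and C8); side chain C9=C10(Me)–C11/C12(Me) oxirane–C13=C14–C15O2H; β is the face of H1/H8a. The C10–C11 bond is cut between the alkenyl carbon C10 and the oxirane carbon C11: forward, the (E)-alkenylzinc made from the C9≡C10 methylalkyne 29 adds to the aldehyde carbon C11 of epoxy aldehyde 34.
2. Feature that makes this possible: C11 is an oxirane carbon next to the quaternary oxirane carbon C12 (O, Me), and C12 is γ to the C15 carboxyl. The C11–C12 oxirane can therefore come from its transposed isomer, a temporary C12–C13 oxirane (a β,γ-epoxy ester, not in the target). This temporary ring makes C11 a plain aldehyde on a rigid, stereodefined α-carbon for the union; its E1cB opening then gives the C13=C14 enoate and frees the C12 alkoxide, which closes the target oxirane on C11 with inversion.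
3. Decalin 29: ring B starts as the benzene ring of a 2,6-dimethylphenol. C1 is set by Rh-catalysed asymmetric conjugate arylation of furan-2(5H)-one, ring A is closed by Pd-catalysed ketone α-arylation (C4–C4a), and all-cis hydrogenation of the arene (dearomatization, anti to the C1 substituent) sets C6, C7, C8 and C8a.
4. The 1,3-diene is built last on ring A (Saegusa enone C4=C4a, α'-dienyl triflate, methylation at C3). Both ketones travel as silyl-protected alcohols and are unveiled by a final double oxidation, so C6/C8 and the deconjugated acetonyl ketone never meet base.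
5. Ring order: ring B (aromatic, bought) → ring A (step 11) → temporary C12–C13 oxirane (step 24) → target C11–C12 oxirane (step 27).

Key step: step 26

Assumption: 3-bromo-2,6-dimethylphenol (1) is taken as purchasable; otherwise it follows in one step from 3-bromo-2,6-dimethylaniline by diazotisation and hydrolysis.

Abbreviations: TBS = tert-butyldimethylsilyl, Piv = pivaloyl, Tf = trifluoromethanesulfonyl, Ms = methanesulfonyl, TMSE = 2-(trimethylsilyl)ethyl, DMP = Dess–Martin periodinane.

**Route**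

Step 1
Reactants: 1 3-bromo-2,6-dimethylphenol
Product: 2 (3-bromo-2,6-dimethylphenoxy)(tert-butyl)dimethylsilane
Conditions: TBSCl, imidazole, DMF, 40 °C
Reagents that add atoms: tert-butyldimethylsilyl chloride, C[Si](C)(Cl)C(C)(C)C
Why: O-silylation of the hindered phenol installs the group that later becomes the C7 silyl ether.

Step 2
Reactants: 2 aryl bromide
Product: 4 [3-(TBSO)-2,4-dimethylphenyl]boronic acid, via aryllithium 3 (not isolated)
Conditions: n-BuLi, THF, −78 °C; B(OiPr)3; then cold 1 M HCl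
Reagents that add atoms: triisopropyl borate, CC(C)OB(OC(C)C)OC(C)C; water, O
Why: Bromine–lithium exchange followed by borylation and hydrolysis gives the boronic acid at the future C8a.

Step 3
Reactants: 4 boronic acid; 5 furan-2(5H)-one
Product: 6 (R)-4-[3-(TBSO)-2,4-dimethylphenyl]dihydrofuran-2(3H)-one
Conditions: [Rh(OH)((R)-BINAP)]2 (cat.), dioxane/H2O 10:1, 50 °C
Reagents that add atoms: none
Why: Rh-catalysed asymmetric conjugate arylation (Hayashi–Miyaura reaction) sets C1 by ligand control; (R)-BINAP is expected to give the (R)-lactone by analogy with cyclic enones and unsaturated lactones.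

Step 4
Reactants: 7 ethyl (S)-lactate
Product: 8 ethyl (S)-2-(TBSO)propanoate
Conditions: TBSCl, imidazole, DMF, rt
Reagents that add atoms: tert-butyldimethylsilyl chloride, C[Si](C)(Cl)C(C)(C)C
Why: Silylation protects the carbinol that serves as the masked acetonyl ketone; the stereocentre comes from the chiral pool and is removed in step 29.

Step 5
Reactants: 8 silyloxy ester
Product: 9 (S)-2-(TBSO)propan-1-ol
Conditions: DIBAL-H (2.2 equiv), CH2Cl2, −78 → 0 °C; Rochelle salt
Reagents that add atoms: none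
Why: Hydride reduction of the ester to the primary alcohol leaves the α-stereocentre untouched.

Step 6
Reactants: 9 alcohol
Product: 10 (S)-2-(TBSO)propyl triflate
Conditions: Tf2O, 2,6-lutidine, CH2Cl2, −78 °C; used at once
Reagents that add atoms: trifluoromethanesulfonic anhydride, O=S(=O)(OS(=O)(=O)C(F)(F)F)C(F)(F)F
Why: O-sulfonylation gives a primary triflate reactive enough to alkylate an enolate despite the β-silyloxy group.

Step 7
Reactants: 6 lactone; 10 triflate
Product: 12 (3S,4R)-trans-4-[3-(TBSO)-2,4-dimethylphenyl]-3-[(S)-2-(TBSO)propyl]dihydrofuran-2(3H)-one, via lactone lithium enolate 11 (not isolated)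
Conditions: LiHMDS, THF, −78 °C; then 10, −78 → −30 °C
Reagents that add atoms: none
Why: Lactone enolate alkylation (SN2) occurs anti to the C1 aryl group and at the only α-carbon (C2); the C2 configuration is of no consequence because C2 becomes sp2 in step 20.

Step 8
Reactants: 12 alkylated lactone
Product: 13 (3S,4R)-4-[3-(TBSO)-2,4-dimethylphenyl]-5-hydroxy-3-[(S)-2-(TBSO)propyl]pentan-2-one (in equilibrium with its cyclic hemiketal)
Conditions: MeLi (1.05 equiv), THF, −78 °C; aq NH4Cl
Reagents that add atoms: methyllithium, [Li]C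
Why: Mono-addition of MeLi to the lactone (tetrahedral lithium hemiketalate stable at −78 °C) introduces C4 as a methyl ketone and frees the C9 hydroxyl.

Step 9
Reactants: 13 hydroxy ketone
Product: 14 keto pivalate (pivalate ester of the primary C9–OH of 13)
Conditions: PivCl, pyridine, DMAP (cat.), CH2Cl2, 0 °C → rt
Reagents that add atoms: pivaloyl chloride, CC(C)(C)C(Cl)=O
Why: Acylation of the open-chain primary alcohol fixes the ketone form and protects C9–OH orthogonally to the silyl ethers.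

Step 10
Reactants: 14 keto pivalate
Product: 15 bromo keto pivalate (14 brominated at the arene carbon para to OTBS, the future C4a)
Conditions: NBS, MeCN, 0 °C
Reagents that add atoms: N-bromosuccinimide, O=C1CCC(=O)N1Br
Why: Electrophilic aromatic bromination goes to the only free position para to the silyloxy group.

Step 11
Reactants: 15 bromo keto pivalate
Product: 16 2-tetralone (ring A closed; C3 ketone, C1 α-CH2OPiv, C2 α-[(S)-2-(TBSO)propyl], 1,2-cis; ring B aromatic with C6/C8 methyls and C7 OTBS)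
Conditions: Pd2(dba)3 (cat.), Xantphos, K3PO4, toluene, 80 °C
Reagents that add atoms: none
Why: Intramolecular Pd-catalysed ketone α-arylation (6-exo closure of C4 onto C4a) can only use the methyl-side enolate, since the C2 enolate would give a four-membered ring.

Step 12
Reactants: 16 2-tetralone
Product: 17 ethylene ketal of 16 at C3
Conditions: ethylene glycol, PPTS (cat.), benzene, reflux, Dean–Stark
Reagents that add atoms: ethylene glycol, OCCO
Why: Ketalisation protects the C3 ketone for the organolithium steps and fixes C2.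

Step 13
Reactants: 17 tetralin ketal
Product: 18 all-cis perhydro compound (cis-fused decalin; H1, H4a, H6, H7, H8, H8a all β; C6-Me, C7-OTBS, C8-Me α; C1 α-CH2OPiv)
Conditions: H2 (50 bar), cyclic (alkyl)(amino)carbene–Rh(cod)Cl precatalyst (3 mol %), 4 Å MS, hexane, 40 °C
Reagents that add atoms: none
Why: Cis-selective arene hydrogenation (dearomatization) delivers all six hydrogens to the ring-B face anti to the C1 CH2OPiv group (held pseudo-axial by peri strain with the C8 methyl), setting C6, C7, C8 and C8a with H8a cis to H1.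

Step 14
Reactants: 18 pivalate
Product: 19 primary alcohol (C9–OH)
Conditions: DIBAL-H (2.5 equiv), CH2Cl2, −78 °C; Rochelle salt
Reagents that add atoms: none
Why: Reductive cleavage of the pivalate leaves silyl ethers and ketal intact.

Step 15
Reactants: 19 alcohol
Product: 20 aldehyde (C9)
Conditions: DMP, NaHCO3, CH2Cl2, 0 °C
Reagents that add atoms: none
Why: Buffered Dess–Martin oxidation gives the aldehyde without epimerising the α-stereocentre C1.

Step 16
Reactants: 20 aldehyde
Product: 21 1,1-dibromoalkene (C1–CH=CBr2)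
Conditions: CBr4, PPh3, 2,6-lutidine, CH2Cl2, 0 °C
Reagents that add atoms: carbon tetrabromide, BrC(Br)(Br)Br
Why: Ramirez dibromo-olefination (first stage of the Corey–Fuchs reaction) adds C10 under non-epimerising conditions.

Step 17
Reactants: 21 dibromoalkene
Product: 23 1-propynyl ketal (C1–C≡C–CH3), via lithium acetylide 22 (not isolated)
Conditions: n-BuLi (2.2 equiv), THF, −78 °C; then MeI, −78 °C → rt
Reagents that add atoms: iodomethane, CI
Why: Corey–Fuchs elimination and exchange give the lithium acetylide, which is C-methylated to the internal alkyne C9≡C10–CH3.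

Step 18
Reactants: 23 ketal
Product: 24 C3 ketone
Conditions: PPTS, acetone/H2O 10:1, 55 °C
Reagents that add atoms: water, O
Why: Mild acid hydrolysis removes the dioxolane while the secondary TBS ethers and the alkyne stay.

Step 19
Reactants: 24 ketone
Product: 26 enone (C3=O, C4=C4a), via trimethylsilyl enol ether 25 (not isolated)
Conditions: LDA, TMSCl, THF, −78 °C; then Pd(OAc)2 (1.1 equiv), MeCN, rt
Reagents that add atoms: none
Why: Kinetic enolisation goes to the CH2 (C4) rather than the tertiary C2, and Saegusa–Ito oxidation with β-hydride loss of H4a gives the C4=C4a enone.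

Step 20
Reactants: 26 enone
Product: 28 dienyl triflate (C2=C3(OTf)–C4=C4a), via potassium dienolate 27 (not isolated)
Conditions: KHMDS, THF, −78 °C; then PhNTf2, −78 → −40 °C
Reagents that add atoms: N-phenylbis(trifluoromethanesulfonimide), O=S(=O)(N(c1ccccc1)S(=O)(=O)C(F)(F)F)C(F)(F)F
Why: Kinetic α'-deprotonation of the enone at C2 and O-triflation of the cross-conjugated dienolate fix the diene position.

Step 21
Reactants: 28 dienyl triflate
Product: 29 diene alkyne (decalin fragment: C2=C3(Me)–C4=C4a diene, C1 α-propynyl, C7 α-OTBS, side-chain OTBS)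
Conditions: Me2CuLi, THF, −20 → 0 °C
Reagents that add atoms: lithium dimethylcuprate, [Li+].C[Cu-]C
Why: Cuprate coupling of the enol triflate puts the C3 methyl in place with retention of the diene position.

Step 22
Reactants: 30 4-methylpent-3-enoic acid
Product: 31 2-(trimethylsilyl)ethyl 4-methylpent-3-enoate
Conditions: 2-(trimethylsilyl)ethanol, DCC, DMAP (cat.), CH2Cl2, 0 °C → rt
Reagents that add atoms: 2-(trimethylsilyl)ethanol, C[Si](C)(C)CCO
Why: Steglich esterification gives a fluoride-cleavable ester acidic enough at C14 for the later E1cB step.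

Step 23
Reactants: 31 ester
Product: 32 2-(trimethylsilyl)ethyl (E)-5-hydroxy-4-methylpent-3-enoate
Conditions: SeO2 (0.5 equiv), t-BuOOH, CH2Cl2, rt
Reagents that add atoms: tert-butyl hydroperoxide (terminal oxidant, oxygen delivered via SeO2), CC(C)(C)OO
Why: SeO2 allylic oxidation (ene reaction, then [2,3]-shift) hydroxylates the (E)-methyl of the trisubstituted alkene and gives the E-allylic alcohol (C11).

Step 24
Reactants: 32 allylic alcohol
Product: 33 2-(trimethylsilyl)ethyl 2-[(2R,3R)-3-(hydroxymethyl)-3-methyloxiran-2-yl]acetate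
Conditions: Ti(OiPr)4 (10 mol %), D-(−)-diisopropyl tartrate (12 mol %), t-BuOOH, 4 Å MS, CH2Cl2, −20 °C
Reagents that add atoms: tert-butyl hydroperoxide, CC(C)(C)OO
Why: Sharpless asymmetric epoxidation sets C12 (and, temporarily, C13) by reagent control; the D-(−)-tartrate should give the (2R,3R) epoxy alcohol.

Step 25
Reactants: 33 epoxy alcohol
Product: 34 2-(trimethylsilyl)ethyl 2-[(2R,3S)-3-formyl-3-methyloxiran-2-yl]acetate
Conditions: DMP, NaHCO3, CH2Cl2, 0 °C; used at once
Reagents that add atoms: none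
Why: Neutral Dess–Martin oxidation gives the α,β-epoxy aldehyde, whose α-carbon is quaternary and cannot epimerise.

Step 26
Reactants: 29 diene alkyne; 34 epoxy aldehyde
Product: 37 anti-epoxy alcohol (9E; 11R,12R,13R; C11–OH, temporary C12–C13 oxirane), via alkenylzirconocene 35 (not isolated), via alkenylmethylzinc 36 (not isolated)
Conditions: Cp2Zr(H)Cl, CH2Cl2, rt → 40 °C; then toluene, Me2Zn, −65 °C; then 34, −65 → 0 °C; aq NH4Cl
Reagents that add atoms: none
Why: Cp2Zr(H)Cl adds H–Zr syn across C9≡C10 and, after equilibration, places Zr on C10 (the methyl-bearing, less hindered terminus, C9 being flanked by the branched ring carbon C1), which fixes the E geometry of C9=C10; Zr→Zn exchange with Me2Zn proceeds with retention and the alkenylzinc adds 1,2 to the aldehyde carbon C11 of 34. The closest known reaction type is the one-flask hydrozirconation/transmetalation/aldehyde alkenylation of alkynes. No ring is closed. The new stereocentre C11 is controlled by the adjacent quaternary oxirane carbon C12 of the temporary C12–C13 oxirane: polar Felkin–Anh (Cornforth) addition anti to the C12–O bond should give the anti (erythro) epoxy alcohol, the usual outcome of non-chelating additions to α,β-epoxy aldehydes and the epimer that the later inversion at C11 requires. The step needs regioselective hydrometalation (secured by the C1 branch versus methyl), chemoselectivity for the aldehyde over the TMSE ester and its acidic C14–H (secured by the low basicity of the alkenylzinc) and facial selectivity at C11 (secured by the rigid epoxy aldehyde). In this one operation the carbon skeleton is completed, the trisubstituted (E)-alkene is made and the C11 oxygen and configuration are installed.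

Step 27
Reactants: 37 anti-epoxy alcohol
Product: 40 vinyl oxirane enoate (11S,12S; 13E; TMSE ester, two TBS ethers), via allylic mesylate 38 (not isolated), via hydroxy mesylate 39 (not isolated)
Conditions: Ms2O, Et3N, CH2Cl2, −20 °C; then DBU, −20 → 0 °C (one flask)
Reagents that add atoms: none
Why: After O-mesylation of C11–OH, DBU triggers E1cB opening of the β,γ-epoxy ester (C14–H removed, C13–O cleaved, E-enoate formed) and the freed C12 alkoxide closes the oxirane on C11 by intramolecular Williamson displacement (3-exo-tet, inversion at C11, retention at C12).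

Step 28
Reactants: 40 protected vinyl oxirane
Product: 41 dihydroxy acid (free C15 acid, C7–OH and side-chain carbinol)
Conditions: TBAF, THF, 0 → 40 °C; pH 5 buffer work-up
Reagents that add atoms: none
Why: Fluoride removes both TBS ethers and fragments the TMSE ester (β-elimination to ethene); the quaternary C12 blocks base-induced opening of the γ,δ-epoxy enoate.

Step 29
Reactants: 41 dihydroxy acid
Product: 42 target, (1S,6S,8R,8aS)-decalin diketone with the (9E,11S,12S,13E) epoxy dienoic acid side chain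
Conditions: DMP (3 equiv), NaHCO3, CH2Cl2, 0 °C → rt
Reagents that add atoms: none
Why: Buffered Dess–Martin oxidation turns both secondary carbinols into the C7 and acetonyl ketones without epimerising C6/C8 or conjugating the β,γ-unsaturated ketone, and it removes the two auxiliary carbinol stereocentres.

**Compound list**

1 | 3-bromo-2,6-dimethylphenol | Cc1ccc(Br)c(C)c1O | starting material
2 | (3-bromo-2,6-dimethylphenoxy)(tert-butyl)dimethylsilane | Cc1ccc(Br)c(C)c1O[Si](C)(C)C(C)(C)C | intermediate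
3 | [3-(TBSO)-2,4-dimethylphenyl]lithium | [Li]c1ccc(C)c(O[Si](C)(C)C(C)(C)C)c1C | intermediate
4 | [3-(TBSO)-2,4-dimethylphenyl]boronic acid | OB(O)c1ccc(C)c(O[Si](C)(C)C(C)(C)C)c1C | intermediate
5 | furan-2(5H)-one | O=C1OCC=C1 | starting material
6 | (R)-4-[3-(TBSO)-2,4-dimethylphenyl]dihydrofuran-2(3H)-one | O=C1C[C@H](c2ccc(C)c(O[Si](C)(C)C(C)(C)C)c2C)CO1 | intermediate
7 | ethyl (S)-lactate | C[C@H](O)C(=O)OCC | starting material
8 | ethyl (S)-2-(TBSO)propanoate | C[C@H](O[Si](C)(C)C(C)(C)C)C(=O)OCC | intermediate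
9 | (S)-2-(TBSO)propan-1-ol | C[C@H](O[Si](C)(C)C(C)(C)C)CO | intermediate
10 | (S)-2-(TBSO)propyl trifluoromethanesulfonate | C[C@H](O[Si](C)(C)C(C)(C)C)COS(=O)(=O)C(F)(F)F | intermediate
11 | lithium enolate of lactone 6 | [Li+].[O-]C1=C[C@H](c2ccc(C)c(O[Si](C)(C)C(C)(C)C)c2C)CO1 | intermediate
12 | (3S,4R)-trans-4-[3-(TBSO)-2,4-dimethylphenyl]-3-[(S)-2-(TBSO)propyl]dihydrofuran-2(3H)-one | C[C@H](O[Si](C)(C)C(C)(C)C)C[C@@H]1C(=O)OC[C@H]1c2ccc(C)c(O[Si](C)(C)C(C)(C)C)c2C | intermediate
13 | (3S,4R)-4-[3-(TBSO)-2,4-dimethylphenyl]-5-hydroxy-3-[(S)-2-(TBSO)propyl]pentan-2-one | C[C@H](O[Si](C)(C)C(C)(C)C)C[C@H](C(C)=O)[C@@H](CO)c1ccc(C)c(O[Si](C)(C)C(C)(C)C)c1C | intermediate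
14 | keto pivalate (C9 pivalate of 13) | C[C@H](O[Si](C)(C)C(C)(C)C)C[C@H](C(C)=O)[C@@H](COC(=O)C(C)(C)C)c1ccc(C)c(O[Si](C)(C)C(C)(C)C)c1C | intermediate
15 | bromo keto pivalate (Br on the arene carbon para to OTBS) | C[C@H](O[Si](C)(C)C(C)(C)C)C[C@H](C(C)=O)[C@@H](COC(=O)C(C)(C)C)c1c(Br)cc(C)c(O[Si](C)(C)C(C)(C)C)c1C | intermediate
16 | 2-tetralone (C3 ketone; C1 α-CH2OPiv and C2 α-[(S)-2-(TBSO)propyl] cis; aromatic ring B with C6/C8 Me and C7 OTBS) | C[C@H](O[Si](C)(C)C(C)(C)C)C[C@@H]1C(=O)Cc2cc(C)c(O[Si](C)(C)C(C)(C)C)c(C)c2[C@@H]1COC(=O)C(C)(C)C | intermediate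
17 | C3 ethylene ketal of 16 | C[C@H](O[Si](C)(C)C(C)(C)C)C[C@@H]1C3(OCCO3)Cc2cc(C)c(O[Si](C)(C)C(C)(C)C)c(C)c2[C@@H]1COC(=O)C(C)(C)C | intermediate
18 | all-cis perhydro ketal pivalate (cis-decalin; ring H all β; C6-Me, C7-OTBS, C8-Me, C1-CH2OPiv α) | C[C@H](O[Si](C)(C)C(C)(C)C)C[C@@H]1C3(OCCO3)C[C@@H]2C[C@H](C)[C@H](O[Si](C)(C)C(C)(C)C)[C@H](C)[C@@H]2[C@@H]1COC(=O)C(C)(C)C | intermediate
19 | primary alcohol (C9–OH) of the all-cis decalin ketal | C[C@H](O[Si](C)(C)C(C)(C)C)C[C@@H]1C3(OCCO3)C[C@@H]2C[C@H](C)[C@H](O[Si](C)(C)C(C)(C)C)[C@H](C)[C@@H]2[C@@H]1CO | intermediate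
20 | C9 aldehyde of the all-cis decalin ketal | C[C@H](O[Si](C)(C)C(C)(C)C)C[C@@H]1C3(OCCO3)C[C@@H]2C[C@H](C)[C@H](O[Si](C)(C)C(C)(C)C)[C@H](C)[C@@H]2[C@@H]1C=O | intermediate
21 | 1,1-dibromoalkene (C1–CH=CBr2) | C[C@H](O[Si](C)(C)C(C)(C)C)C[C@@H]1C3(OCCO3)C[C@@H]2C[C@H](C)[C@H](O[Si](C)(C)C(C)(C)C)[C@H](C)[C@@H]2[C@@H]1C=C(Br)Br | intermediate
22 | lithium acetylide (C1–C≡C–Li) | C[C@H](O[Si](C)(C)C(C)(C)C)C[C@@H]1C3(OCCO3)C[C@@H]2C[C@H](C)[C@H](O[Si](C)(C)C(C)(C)C)[C@H](C)[C@@H]2[C@@H]1C#C[Li] | intermediate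
23 | 1-propynyl decalin ketal | C[C@H](O[Si](C)(C)C(C)(C)C)C[C@@H]1C3(OCCO3)C[C@@H]2C[C@H](C)[C@H](O[Si](C)(C)C(C)(C)C)[C@H](C)[C@@H]2[C@@H]1C#CC | intermediate
24 | 1-propynyl decalin-3-one | C[C@H](O[Si](C)(C)C(C)(C)C)C[C@@H]1C(=O)C[C@@H]2C[C@H](C)[C@H](O[Si](C)(C)C(C)(C)C)[C@H](C)[C@@H]2[C@@H]1C#CC | intermediate
25 | trimethylsilyl enol ether (C3=C4) of 24 | C[C@H](O[Si](C)(C)C(C)(C)C)C[C@@H]1C(O[Si](C)(C)C)=C[C@@H]2C[C@H](C)[C@H](O[Si](C)(C)C(C)(C)C)[C@H](C)[C@@H]2[C@@H]1C#CC | intermediate
26 | enone (C3=O, C4=C4a) | C[C@H](O[Si](C)(C)C(C)(C)C)C[C@@H]1C(=O)C=C2C[C@H](C)[C@H](O[Si](C)(C)C(C)(C)C)[C@H](C)[C@@H]2[C@@H]1C#CC | intermediate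
27 | potassium cross-conjugated dienolate of 26 | C[C@H](O[Si](C)(C)C(C)(C)C)CC1=C([O-])C=C2C[C@H](C)[C@H](O[Si](C)(C)C(C)(C)C)[C@H](C)[C@@H]2[C@@H]1C#CC.[K+] | intermediate
28 | dienyl triflate (C2=C3(OTf)–C4=C4a) | C[C@H](O[Si](C)(C)C(C)(C)C)CC1=C(OS(=O)(=O)C(F)(F)F)C=C2C[C@H](C)[C@H](O[Si](C)(C)C(C)(C)C)[C@H](C)[C@@H]2[C@@H]1C#CC | intermediate
29 | diene alkyne (decalin fragment; C1 α-propynyl, H1/H8a β, C6-Me/C7-OTBS/C8-Me α, side-chain (S)-OTBS) | C[C@H](O[Si](C)(C)C(C)(C)C)CC1=C(C)C=C2C[C@H](C)[C@H](O[Si](C)(C)C(C)(C)C)[C@H](C)[C@@H]2[C@@H]1C#CC | intermediate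
30 | 4-methylpent-3-enoic acid | CC(C)=CCC(=O)O | starting material
31 | 2-(trimethylsilyl)ethyl 4-methylpent-3-enoate | CC(C)=CCC(=O)OCC[Si](C)(C)C | intermediate
32 | 2-(trimethylsilyl)ethyl (E)-5-hydroxy-4-methylpent-3-enoate | OC/C(C)=C/CC(=O)OCC[Si](C)(C)C | intermediate
33 | 2-(trimethylsilyl)ethyl 2-[(2R,3R)-3-(hydroxymethyl)-3-methyloxiran-2-yl]acetate | OC[C@@]1(C)O[C@@H]1CC(=O)OCC[Si](C)(C)C | intermediate
34 | 2-(trimethylsilyl)ethyl 2-[(2R,3S)-3-formyl-3-methyloxiran-2-yl]acetate | O=C[C@@]1(C)O[C@@H]1CC(=O)OCC[Si](C)(C)C | intermediate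
35 | (E)-alkenylzirconocene chloride (Zr on C10) | C[C@H](O[Si](C)(C)C(C)(C)C)CC1=C(C)C=C2C[C@H](C)[C@H](O[Si](C)(C)C(C)(C)C)[C@H](C)[C@@H]2[C@@H]1/C=C(\C)[Zr](Cl)(C1C=CC=C1)C1C=CC=C1 | intermediate
36 | (E)-alkenyl(methyl)zinc (Zn on C10) | C[C@H](O[Si](C)(C)C(C)(C)C)CC1=C(C)C=C2C[C@H](C)[C@H](O[Si](C)(C)C(C)(C)C)[C@H](C)[C@@H]2[C@@H]1/C=C(\C)[Zn]C | intermediate
37 | anti-epoxy alcohol (9E; 11R,12R,13R) | C[C@H](O[Si](C)(C)C(C)(C)C)CC1=C(C)C=C2C[C@H](C)[C@H](O[Si](C)(C)C(C)(C)C)[C@H](C)[C@@H]2[C@@H]1/C=C(\C)[C@@H](O)[C@@]1(C)O[C@@H]1CC(=O)OCC[Si](C)(C)C | intermediate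
38 | C11 mesylate of 37 | C[C@H](O[Si](C)(C)C(C)(C)C)CC1=C(C)C=C2C[C@H](C)[C@H](O[Si](C)(C)C(C)(C)C)[C@H](C)[C@@H]2[C@@H]1/C=C(\C)[C@@H](OS(C)(=O)=O)[C@@]1(C)O[C@@H]1CC(=O)OCC[Si](C)(C)C | intermediate
39 | hydroxy mesylate enoate (C12–OH, C11–OMs, 13E) | C[C@H](O[Si](C)(C)C(C)(C)C)CC1=C(C)C=C2C[C@H](C)[C@H](O[Si](C)(C)C(C)(C)C)[C@H](C)[C@@H]2[C@@H]1/C=C(\C)[C@@H](OS(C)(=O)=O)[C@@](C)(O)/C=C/C(=O)OCC[Si](C)(C)C | intermediate
40 | vinyl oxirane enoate (11S,12S; TMSE ester, bis-TBS ether) | C[C@H](O[Si](C)(C)C(C)(C)C)CC1=C(C)C=C2C[C@H](C)[C@H](O[Si](C)(C)C(C)(C)C)[C@H](C)[C@@H]2[C@@H]1/C=C(\C)[C@@H]1O[C@@]1(C)/C=C/C(=O)OCC[Si](C)(C)C | intermediate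
41 | dihydroxy acid | C[C@H](O)CC1=C(C)C=C2C[C@H](C)[C@H](O)[C@H](C)[C@@H]2[C@@H]1/C=C(\C)[C@@H]1O[C@@]1(C)/C=C/C(=O)O | intermediate
42 | CNP0214881.1 | CC(=O)CC1=C(C)C=C2C[C@H](C)C(=O)[C@H](C)[C@@H]2[C@@H]1/C=C(\C)[C@@H]1O[C@@]1(C)/C=C/C(=O)O | target

**Count and risks**

Total step count: 29. Longest linear sequence: 22 steps (steps 1–3, 7–21, 26–29, from 1 to 42).

Steps most likely to fail:

- **Step 26.** The alkenylzinc addition may show poor facial selectivity at C11, because the methyl group and the oxirane ring carbon on C12 differ little in size, or competing chelation may erode it. The fallback keeps the union but sets C11 by reduction. It sets out from 29 and 34: the coupling is run as before and the crude mixture of 37 and its C11 epimer, the syn-epoxy alcohol F4, is oxidised with Dess–Martin periodinane (NaHCO3, CH2Cl2) to the α,β-epoxy enone F5. Zinc borohydride (Et2O, −20 °C) then reduces the chelated epoxy ketone 1,2 to the anti (erythro) epoxy alcohol, and the route is rejoined at 37.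

- **Step 27.** The allylic C11 sulfonate may be lost by ionisation or SN2' attack before the E1cB step has released the C12 alkoxide. The fallback separates the two events and sets out from 37. DBU alone (CH2Cl2, 0 °C → rt) opens the β,γ-epoxy ester to the diol enoate F6. Mitsunobu cyclodehydration (PPh3, DIAD, toluene, 0 °C → rt) then activates the secondary allylic C11–OH as its oxyphosphonium salt and the tertiary C12–OH displaces it with inversion, which returns the route to 40.

- **Step 13.** Reduction of the crowded, pentasubstituted aryl silyl ether may be incomplete, may cleave the C–O bond, or may deliver hydrogen from both faces. The fallback reduces the ring in two stages and sets out from 17. The aryl silyl ether is cleaved selectively (KHF2, MeOH) to the phenol F1. Pd/C-catalysed hydrogenation of the phenol (H2, cyclohexane) stops at the ketone and should give the cis-fused all-cis decalinone F2, whose α-methyl groups can still settle cis-diequatorial. L-Selectride (THF, −78 °C) attacks from the equatorial direction to give the all-cis axial alcohol F3, and TBSOTf/2,6-lutidine returns the route to 18.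

Further compounds
F1 | step 13 | phenol from 17 (free C7–OH on aromatic ring B) | C[C@H](O[Si](C)(C)C(C)(C)C)C[C@@H]1C3(OCCO3)Cc2cc(C)c(O)c(C)c2[C@@H]1COC(=O)C(C)(C)C
F2 | step 13 | all-cis cis-fused decalin-7-one ketal pivalate | C[C@H](O[Si](C)(C)C(C)(C)C)C[C@@H]1C3(OCCO3)C[C@@H]2C[C@H](C)C(=O)[C@H](C)[C@@H]2[C@@H]1COC(=O)C(C)(C)C
F3 | step 13 | all-cis C7 alcohol (desilyl analogue of 18) | C[C@H](O[Si](C)(C)C(C)(C)C)C[C@@H]1C3(OCCO3)C[C@@H]2C[C@H](C)[C@H](O)[C@H](C)[C@@H]2[C@@H]1COC(=O)C(C)(C)C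
F4 | step 26 | syn-epoxy alcohol (C11 epimer of 37) | C[C@H](O[Si](C)(C)C(C)(C)C)CC1=C(C)C=C2C[C@H](C)[C@H](O[Si](C)(C)C(C)(C)C)[C@H](C)[C@@H]2[C@@H]1/C=C(\C)[C@H](O)[C@@]1(C)O[C@@H]1CC(=O)OCC[Si](C)(C)C
F5 | step 26 | α,β-epoxy enone (C11 ketone) | C[C@H](O[Si](C)(C)C(C)(C)C)CC1=C(C)C=C2C[C@H](C)[C@H](O[Si](C)(C)C(C)(C)C)[C@H](C)[C@@H]2[C@@H]1/C=C(\C)C(=O)[C@@]1(C)O[C@@H]1CC(=O)OCC[Si](C)(C)C
F6 | step 27 | diol enoate (C11–OH, C12–OH, 13E) | C[C@H](O[Si](C)(C)C(C)(C)C)CC1=C(C)C=C2C[C@H](C)[C@H](O[Si](C)(C)C(C)(C)C)[C@H](C)[C@@H]2[C@@H]1/C=C(\C)[C@@H](O)[C@@](C)(O)/C=C/C(=O)OCC[Si](C)(C)C
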